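The route rests on reading the O6–C6–C7–C8(O) triad of the ten-membered carbocycle (C1–C10), where the γ-lactone ring (O6, C6, C7, C11, C12) meets the C8 ester, as an isoxazoline that bridges C6 and C8 across C7. A C8 nitrile oxide adds to the E C6=C7 end of a Z,E-dienoate. This one operation forms C7–C8 and O–C6, closes carbocycle and heterocycle, and sets C6 and C7. The precursor is an open-chain epoxy dienoate oxime: a citramalate-derived C8–C10/C1–C3 epoxy aldehyde joined at C3–C4 to a butynol-derived Z-iodoalkene that already carries the C5–C7/C11–C12 ester arm.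

Key step: step 17

Remark: germacrane locants are used (ring C1–C10, lactone carbons C11–C13, C14 on C10, C15 on C4); C3 is an auxiliary stereocentre that ends as the ketone, and its 3S epimer is carried because it is the expected Felkin product and should place the tether on the required alkene face.

Step 1
Reactants: 1 (R)-citramalic acid
Product: 2 2-[(4R)-2,2,4-trimethyl-5-oxo-1,3-dioxolan-4-yl]acetic acid
Conditions: Me2C(OMe)2, TsOH·H2O (cat.), rt
Reagents that add atoms: 2,2-dimethoxypropane, COC(C)(C)OC
Why: Acid-catalysed acetal exchange closes the five-membered dioxolanone on the α-hydroxy acid only, which differentiates the two carboxyl groups without touching the C10 stereocentre.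

Step 2
Reactants: 2 dioxolanone acid
Product: 4 (3R)-3-hydroxy-3-methyloxolan-2-one, via dioxolanone alcohol 3 (not isolated)
Conditions: BH3·SMe2, THF, 0 °C to rt; MeOH quench; then TsOH·H2O (cat.), CH2Cl2, rt
Reagents that add atoms: none
Why: Borane reduces the free carboxylic acid chemoselectively beside the dioxolanone carbonyl (carboxylic acid reduction), and acid-catalysed transesterification of the liberated primary alcohol onto the dioxolanone releases acetone and gives the hydroxy lactone with C10 unchanged.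

Step 3
Reactants: 4 hydroxy lactone
Product: 5 (3R)-3-methyloxolane-2,3-diol (lactol; anomer mixture)
Conditions: iBu2AlH (2.2 equiv), CH2Cl2/THF, −78 °C; potassium sodium tartrate (aq)
Reagents that add atoms: none
Why: Partial reduction of a lactone with iBu2AlH at low temperature stops at the lactol because the aluminium hemiacetal is stable until quench; the first equivalent is consumed by the tertiary hydroxyl.

Step 4
Reactants: 5 lactol
Product: 6 ethyl (2E,4R)-4,6-dihydroxy-4-methylhex-2-enoate
Conditions: Ph3P=CHCO2Et, PhCO2H (cat.), THF, 50 °C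
Reagents that add atoms: ethyl (triphenylphosphoranylidene)acetate, CCOC(=O)C=P(c1ccccc1)(c1ccccc1)c1ccccc1
Why: Wittig olefination of the open hydroxy aldehyde form of the lactol with a stabilised ylide gives the E enoate through the more stable trans oxaphosphetane; acid buffering and the quaternary carbon next to the β-position should hold back oxa-Michael closure of the primary hydroxyl.

Step 5
Reactants: 6 diol enoate
Product: 7 ethyl (2E,4R)-4-methyl-4,6-bis(triethylsilyloxy)hex-2-enoate
Conditions: Et3SiOTf, 2,6-lutidine, CH2Cl2, −78 to 0 °C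
Reagents that add atoms: triethylsilyl trifluoromethanesulfonate, CC[Si](CC)(CC)OS(=O)(=O)C(F)(F)F
Why: Silyl triflate with 2,6-lutidine silylates the primary and the tertiary hydroxyl in one operation (silyl ether formation), and the two TES ethers differ enough in hindrance to be distinguished in step 15.

Step 6
Reactants: 7 bis-TES enoate
Product: 8 (2E,4R)-4-methyl-4,6-bis(triethylsilyloxy)hex-2-en-1-ol
Conditions: iBu2AlH, CH2Cl2, −78 °C
Reagents that add atoms: none
Why: iBu2AlH reduces the enoate by two 1,2-hydride additions to the E allylic alcohol (ester reduction) and leaves silyl ethers and alkene geometry alone.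

Step 7
Reactants: 8 allylic alcohol
Product: 9 [(2S,3R)-3-[(2R)-2,4-bis(triethylsilyloxy)butan-2-yl]oxiran-2-yl]methanol
Conditions: Ti(OiPr)4, L-(+)-diethyl tartrate, tBuOOH, 4 Å molecular sieves, CH2Cl2, −20 °C
Reagents that add atoms: tert-butyl hydroperoxide, CC(C)(C)OO
Why: Sharpless asymmetric epoxidation of the primary E allylic alcohol: the titanium tartrate complex with L-(+)-diethyl tartrate delivers oxygen to the alkene face that gives the C1/C2 epoxide of the target (2S,3R by the locants of 9), the trans relationship follows from the E geometry, and reagent control should dominate the adjacent quaternary C10.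

Step 8
Reactants: 9 epoxy alcohol
Product: 10 (2R,3R)-3-[(2R)-2,4-bis(triethylsilyloxy)butan-2-yl]oxirane-2-carbaldehyde
Conditions: Dess–Martin periodinane, NaHCO3, CH2Cl2, 0 °C to rt
Reagents that add atoms: none
Why: Buffered Dess–Martin oxidation gives the epoxy aldehyde under conditions that neither open the epoxide nor epimerise C2.

Step 9
Reactants: 11 but-2-yn-1-ol
Product: 13 (Z)-3-iodobut-2-en-1-ol, via alkenylalanate 12 (not isolated)
Conditions: NaAlH2(OCH2CH2OMe)2, THF, 0 °C to rt; then I2, THF, −78 °C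
Reagents that add atoms: iodine, II
Why: Hydroxyl-directed trans-hydroalumination of the propargylic alcohol places aluminium on the distal, methyl-bearing carbon inside a five-membered alanate, and iodinolysis with retention gives the Z iodoalkene in which iodine (the later C3–C4 bond) is cis to the C6 carbon.

Step 10
Reactants: 13 (Z)-3-iodobut-2-en-1-ol
Product: 14 (Z)-3-iodobut-2-enal
Conditions: MnO2, CH2Cl2, rt, dark
Reagents that add atoms: none
Why: MnO2 oxidises the allylic alcohol selectively to the enal (allylic oxidation) under neutral heterogeneous conditions that preserve the Z geometry.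

Step 11
Reactants: 14 (Z)-3-iodobut-2-enal
Product: 15 (Z)-4-iodopenta-1,3-diene
Conditions: Ph3PCH3Br, KN(SiMe3)2, THF, −78 to 0 °C; product kept in solution
Reagents that add atoms: methyltriphenylphosphonium bromide, C[P+](c1ccccc1)(c1ccccc1)c1ccccc1.[Br-]
Why: Wittig methylenation with the non-stabilised ylide converts the aldehyde into the terminal alkene needed for metathesis and does not affect the trisubstituted iodoalkene.

Step 12
Reactants: 15 (Z)-4-iodopenta-1,3-diene; 16 methyl but-3-enoate
Product: 17 methyl (3E,5Z)-6-iodohepta-3,5-dienoate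
Conditions: (H2IMes)(PCy3)Cl2Ru=CHPh (second-generation Grubbs catalyst, cat.), 1,4-benzoquinone (cat.), 16 in excess, CH2Cl2, 40 °C
Reagents that add atoms: none
Why: Olefin cross-metathesis takes place only at the monosubstituted diene terminus (the iodinated trisubstituted alkene is inert), is driven by loss of ethylene and should favour the conjugated E alkene thermodynamically, while benzoquinone suppresses ruthenium hydride migration of the β,γ-double bond; any Z isomer is removed at this cheap stage.

Step 13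
Reactants: 10 epoxy aldehyde; 17 dienyl iodide ester
Product: 19 methyl (3E,5Z,7S)-7-[(2S,3R)-3-[(2R)-2,4-bis(triethylsilyloxy)butan-2-yl]oxiran-2-yl]-7-hydroxy-6-methylhepta-3,5-dienoate, via alkenylchromium 18 (not isolated)
Conditions: CrCl2 (excess), NiCl2 (cat.), DMSO, rt
Reagents that add atoms: none
Why: Nozaki–Hiyama–Kishi coupling: nickel-catalysed insertion into the carbon–iodine bond and transfer to chromium give an alkenylchromium that keeps the Z geometry and adds only to the aldehyde (ester and epoxide tolerated), and Felkin–Anh attack anti to the epoxide C2–O bond should favour the 3S (anti) carbinol.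

Step 14
Reactants: 19 dienyl carbinol
Product: 20 methyl (3E,5Z,7S)-7-[(2R,3R)-3-[(2R)-2,4-bis(triethylsilyloxy)butan-2-yl]oxiran-2-yl]-7-[tert-butyl(dimethyl)silyl]oxy-6-methylhepta-3,5-dienoate
Conditions: tBuMe2SiOTf, 2,6-lutidine, CH2Cl2, −78 °C
Reagents that add atoms: tert-butyldimethylsilyl trifluoromethanesulfonate, CC(C)(C)[Si](C)(C)OS(=O)(=O)C(F)(F)F
Why: Silyl triflate and 2,6-lutidine at low temperature silylate the hindered secondary allylic alcohol (silyl ether formation) faster than the Lewis acid can open the neighbouring epoxide.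

Step 15
Reactants: 20 tris-silyl ether
Product: 22 methyl (3E,5Z,7S)-7-[tert-butyl(dimethyl)silyl]oxy-6-methyl-7-[(2R,3R)-3-[(2R)-4-oxo-2-(triethylsilyloxy)butan-2-yl]oxiran-2-yl]hepta-3,5-dienoate, via alkoxysulfonium chloride 21 (not isolated)
Conditions: (COCl)2, DMSO, CH2Cl2, −78 to −30 °C; then Et3N, −78 to 0 °C
Reagents that add atoms: none
Why: Swern oxidation applied to a primary triethylsilyl ether: the chlorosulfonium reagent exchanges onto the unhindered primary oxygen with loss of the silyl group and the alkoxysulfonium ylide collapses to the aldehyde, whereas the tertiary TES and secondary TBS ethers are too hindered to react.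

Step 16
Reactants: 22 C8 aldehyde
Product: 23 epoxy Z,E-dienoate oxime (C8 E-aldoxime of 22)
Conditions: NH2OH·HCl, pyridine, EtOH, 0 °C to rt
Reagents that add atoms: hydroxylamine hydrochloride, NO.Cl
Why: Condensation of the aldehyde with hydroxylamine under pyridine buffering (oxime formation) leaves epoxide, ester and silyl ethers intact; oxime geometry is of no consequence because both isomers give the same nitrile oxide.

Step 17
Reactants: 23 epoxy Z,E-dienoate oxime
Product: 26 bridged isoxazoline (1R,2R,3S,6S,7R,10R), via hydroximoyl chloride 24 (not isolated), via nitrile oxide 25 (not isolated)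
Conditions: NCS, pyridine (cat.), CHCl3, rt; then slow addition to Et3N, PhMe, 60 °C, high dilution (about 0.002 M)
Reagents that add atoms: none
Why: N-Chlorosuccinimide converts the aldoxime into the hydroximoyl chloride and triethylamine eliminates HCl to the C8 nitrile oxide, which adds as a 1,3-dipole to C6=C7 in a concerted suprafacial [3+2] cycloaddition with carbon bonding to C7 and oxygen to C6; the closest known reaction type is the intramolecular nitrile oxide–alkene cycloaddition in its macrocyclic variant, which gives bridged isoxazolines. The isoxazoline closes as the five-membered cycloadduct ring, and the ten-membered carbocycle closes in the same event through the C7–C8 bond in the endo mode (both alkene carbons inside the new ring), so that the heterocycle bridges C6 and C8 over C7 in a bicyclo[7.2.1] framework. The relative configuration of C6 and C7 is fixed by the E geometry of C6=C7 (trans H6/H7 on the isoxazoline, which becomes the cis lactone once C12 closes on O6), and their absolute sense by the C3 stereocentre: A(1,3) strain across the Z C4=C5 alkene holds C3–H in the diene plane, puts the C2 arm of the tether on one face and the silyloxy group on the other, and the dipole can only arrive on the tether face, which corresponds to 6S,7R. Regioselectivity is needed between this mode and a nine-membered fused alternative and is secured by the diene rule (oxygen to the carbon that carries the conjugating vinyl group); site selectivity rests on the trisubstituted, more hindered C4=C5 being a far poorer dipolarophile. Slow generation of the dipole at high dilution keeps its stationary concentration low and holds back furoxan dimerisation.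

Step 18
Reactants: 26 bridged isoxazoline
Product: 29 keto lactone (1R,2R,3S,6S,7S,10R), via hydroxy imine 27 (not isolated), via hydroxy ketone ester 28 (not isolated)
Conditions: SmI2, THF, 0 °C; B(OH)3, MeOH/H2O, rt; then PPTS (cat.), PhMe, 40 °C
Reagents that add atoms: water, O
Why: Divalent samarium cleaves the weak N–O bond by two single-electron transfers (reductive isoxazoline opening), boric acid hydrolyses the resulting imine to the C8 ketone, and the C6 hydroxyl, at this point the only hydroxyl that can reach C12, closes the cis γ-lactone under mild acid, so that the lactone is fixed on O6 before a C8 oxygen exists; the non-enolising conditions keep C7.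

Step 19
Reactants: 29 keto lactone
Product: 30 C8 alcohol (1R,2R,3S,6S,7R,8R,10R)
Conditions: NaBH4, CeCl3·7H2O, MeOH/THF, −78 °C
Reagents that add atoms: none
Why: Luche-type borohydride reduction of the ketone: if C11 eclipses the carbonyl, hydride should approach from the ring periphery anti to the C7–C6 bond (Felkin–Anh), which gives the 8R alcohol syn to O6, and the low temperature with cerium buffering avoids β-elimination of the lactone carboxylate and translactonisation.

Step 20
Reactants: 30 C8 alcohol; 31 tiglic acid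
Product: 33 C8 tiglate (1R,2R,3S,6S,7R,8R,10R), via mixed anhydride 32 (not isolated)
Conditions: 2,4,6-Cl3C6H2COCl, Et3N, PhMe, rt; then 30, DMAP, rt
Reagents that add atoms: none
Why: Yamaguchi esterification: DMAP attacks the tigloyl carbonyl of the mixed anhydride and the acylpyridinium acylates the hindered secondary C8 hydroxyl with retention of configuration, leaving the tertiary silyl ether and the E tiglate geometry untouched.

Step 21
Reactants: 33 C8 tiglate
Product: 37 α-methylene lactone (1R,2R,3S,6S,7R,8R,10R), via lithium enolate 34 (not isolated), via Mannich base 35 (not isolated), via ammonium iodide 36 (not isolated)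
Conditions: LiN(SiMe3)2 (1.1 equiv), THF, −78 °C; CH2=NMe2+ I−, −78 to −20 °C; then MeI, CH2Cl2, rt; NaHCO3 (aq)
Reagents that add atoms: N,N-dimethylmethyleneiminium iodide (Eschenmoser's salt), C=[N+](C)C.[I-]
Why: α-Methylenation of a lactone by kinetic enolate formation, Mannich reaction with the iminium salt, N-methylation and base-induced β-elimination of trimethylamine installs C13; the tiglate has no α-hydrogen and is expected to be spared by one equivalent of the hindered amide base at low temperature.

Step 22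
Reactants: 37 α-methylene lactone
Product: 38 C3,C10 diol (1R,2S,3S,6S,7R,8R,10R)
Conditions: HF·pyridine, pyridine, THF, 0 °C to rt
Reagents that add atoms: none
Why: Fluoride-mediated desilylation with pyridine-buffered HF removes the secondary TBS and tertiary TES ethers under conditions mild enough for the epoxide, the tiglate and the α-methylene lactone.

Step 23
Reactants: 38 C3,C10 diol
Product: 39 CNP0383091.1 (1R,2R,6S,7R,8R,10R)
Conditions: Dess–Martin periodinane, NaHCO3, CH2Cl2, 0 °C
Reagents that add atoms: none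
Why: Dess–Martin oxidation converts the secondary allylic C3 alcohol into the enone while the tertiary C10 alcohol cannot react, which erases the auxiliary C3 stereocentre and completes the epoxy enone of the target.

Compound list
1 | (R)-citramalic acid, (2R)-2-hydroxy-2-methylbutanedioic acid | C[C@@](O)(CC(=O)O)C(=O)O | starting material
2 | 2-[(4R)-2,2,4-trimethyl-5-oxo-1,3-dioxolan-4-yl]acetic acid | C[C@]1(CC(=O)O)OC(C)(C)OC1=O | intermediate
3 | (5R)-5-(2-hydroxyethyl)-2,2,5-trimethyl-1,3-dioxolan-4-one (not isolated) | C[C@]1(CCO)OC(C)(C)OC1=O | intermediate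
4 | (3R)-3-hydroxy-3-methyloxolan-2-one | C[C@@]1(O)CCOC1=O | intermediate
5 | (3R)-3-methyloxolane-2,3-diol, anomer mixture at C2 | C[C@@]1(O)CCOC1O | intermediate
6 | ethyl (2E,4R)-4,6-dihydroxy-4-methylhex-2-enoate | CCOC(=O)/C=C/[C@](C)(O)CCO | intermediate
7 | ethyl (2E,4R)-4-methyl-4,6-bis(triethylsilyloxy)hex-2-enoate | CCOC(=O)/C=C/[C@](C)(O[Si](CC)(CC)CC)CCO[Si](CC)(CC)CC | intermediate
8 | (2E,4R)-4-methyl-4,6-bis(triethylsilyloxy)hex-2-en-1-ol | OC/C=C/[C@](C)(O[Si](CC)(CC)CC)CCO[Si](CC)(CC)CC | intermediate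
9 | [(2S,3R)-3-[(2R)-2,4-bis(triethylsilyloxy)butan-2-yl]oxiran-2-yl]methanol | OC[C@@H]1O[C@H]1[C@](C)(O[Si](CC)(CC)CC)CCO[Si](CC)(CC)CC | intermediate
10 | (2R,3R)-3-[(2R)-2,4-bis(triethylsilyloxy)butan-2-yl]oxirane-2-carbaldehyde | O=C[C@@H]1O[C@H]1[C@](C)(O[Si](CC)(CC)CC)CCO[Si](CC)(CC)CC | intermediate
11 | but-2-yn-1-ol | CC#CCO | starting material
12 | sodium alkenylalanate: five-membered 1,2-oxaluminole with aluminium on the methyl-bearing alkene carbon and two 2-methoxyethoxy ligands (not isolated) | CC1=CCO[Al-]1(OCCOC)OCCOC.[Na+] | intermediate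
13 | (Z)-3-iodobut-2-en-1-ol | C/C(I)=C/CO | intermediate
14 | (Z)-3-iodobut-2-enal | C/C(I)=C/C=O | intermediate
15 | (Z)-4-iodopenta-1,3-diene | C=C/C=C(/C)I | intermediate
16 | methyl but-3-enoate | C=CCC(=O)OC | starting material
17 | methyl (3E,5Z)-6-iodohepta-3,5-dienoate | COC(=O)C/C=C/C=C(/C)I | intermediate
18 | alkenylchromium dichloride derived from 17, CrCl2 in place of iodine, geometry retained (not isolated) | COC(=O)C/C=C/C=C(/C)[Cr](Cl)Cl | intermediate
19 | methyl (3E,5Z,7S)-7-[(2S,3R)-3-[(2R)-2,4-bis(triethylsilyloxy)butan-2-yl]oxiran-2-yl]-7-hydroxy-6-methylhepta-3,5-dienoate | COC(=O)C/C=C/C=C(/C)[C@H](O)[C@@H]1O[C@H]1[C@](C)(O[Si](CC)(CC)CC)CCO[Si](CC)(CC)CC | intermediate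
20 | methyl (3E,5Z,7S)-7-[(2R,3R)-3-[(2R)-2,4-bis(triethylsilyloxy)butan-2-yl]oxiran-2-yl]-7-[tert-butyl(dimethyl)silyl]oxy-6-methylhepta-3,5-dienoate | COC(=O)C/C=C/C=C(/C)[C@H](O[Si](C)(C)C(C)(C)C)[C@@H]1O[C@H]1[C@](C)(O[Si](CC)(CC)CC)CCO[Si](CC)(CC)CC | intermediate
21 | alkoxysulfonium chloride: 20 with the primary OSiEt3 replaced by O–S+Me2 Cl− (not isolated) | COC(=O)C/C=C/C=C(/C)[C@H](O[Si](C)(C)C(C)(C)C)[C@@H]1O[C@H]1[C@](C)(O[Si](CC)(CC)CC)CCO[S+](C)C.[Cl-] | intermediate
22 | methyl (3E,5Z,7S)-7-[tert-butyl(dimethyl)silyl]oxy-6-methyl-7-[(2R,3R)-3-[(2R)-4-oxo-2-(triethylsilyloxy)butan-2-yl]oxiran-2-yl]hepta-3,5-dienoate | COC(=O)C/C=C/C=C(/C)[C@H](O[Si](C)(C)C(C)(C)C)[C@@H]1O[C@H]1[C@](C)(O[Si](CC)(CC)CC)CC=O | intermediate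
23 | epoxy Z,E-dienoate oxime: methyl (3E,5Z,7S)-7-[tert-butyl(dimethyl)silyl]oxy-7-[(2R,3R)-3-[(2R,4E)-4-hydroxyimino-2-(triethylsilyloxy)butan-2-yl]oxiran-2-yl]-6-methylhepta-3,5-dienoate | COC(=O)C/C=C/C=C(/C)[C@H](O[Si](C)(C)C(C)(C)C)[C@@H]1O[C@H]1[C@](C)(O[Si](CC)(CC)CC)C/C=N/O | intermediate
24 | C8 hydroximoyl chloride of 23 (not isolated) | COC(=O)C/C=C/C=C(/C)[C@H](O[Si](C)(C)C(C)(C)C)[C@@H]1O[C@H]1[C@](C)(O[Si](CC)(CC)CC)CC(Cl)=NO | intermediate
25 | C8 nitrile oxide (not isolated) | COC(=O)C/C=C/C=C(/C)[C@H](O[Si](C)(C)C(C)(C)C)[C@@H]1O[C@H]1[C@](C)(O[Si](CC)(CC)CC)CC#[N+][O-] | intermediate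
26 | bridged isoxazoline (1R,2R,3S,6S,7R,10R): ten-membered ring C1–C10, O–N=C8 unit spanning C6 and C8 over C7, CH2CO2Me on C7, Z C4=C5, 3-OTBS, 1,2-epoxide, 10-OTES | COC(=O)C[C@H]1[C@@H]2/C=C(/C)[C@H](O[Si](C)(C)C(C)(C)C)[C@@H]3O[C@H]3[C@](C)(O[Si](CC)(CC)CC)CC1=NO2 | intermediate
27 | C6-hydroxy C8-imine (1R,2R,3S,6S,7R,10R) (not isolated) | COC(=O)C[C@H]1[C@@H](O)/C=C(/C)[C@H](O[Si](C)(C)C(C)(C)C)[C@@H]2O[C@H]2[C@](C)(O[Si](CC)(CC)CC)CC1=N | intermediate
28 | C6-hydroxy C8-ketone methyl ester (1R,2R,3S,6S,7S,10R) (not isolated) | COC(=O)C[C@H]1[C@@H](O)/C=C(/C)[C@H](O[Si](C)(C)C(C)(C)C)[C@@H]2O[C@H]2[C@](C)(O[Si](CC)(CC)CC)CC1=O | intermediate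
29 | keto lactone (1R,2R,3S,6S,7S,10R): cis-fused 6,12-olide, C8 ketone, 3-OTBS, 10-OTES | C1C(=O)O[C@H]2/C=C(/C)[C@H](O[Si](C)(C)C(C)(C)C)[C@@H]3O[C@H]3[C@](C)(O[Si](CC)(CC)CC)CC(=O)[C@@H]12 | intermediate
30 | C8 alcohol (1R,2R,3S,6S,7R,8R,10R) | C1C(=O)O[C@H]2/C=C(/C)[C@H](O[Si](C)(C)C(C)(C)C)[C@@H]3O[C@H]3[C@](C)(O[Si](CC)(CC)CC)C[C@@H](O)[C@@H]12 | intermediate
31 | tiglic acid, (2E)-2-methylbut-2-enoic acid | C/C=C(\C)C(=O)O | starting material
32 | tigloyl 2,4,6-trichlorobenzoyl anhydride (not isolated) | C/C=C(\C)C(=O)OC(=O)c1c(Cl)cc(Cl)cc1Cl | intermediate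
33 | C8 tiglate (1R,2R,3S,6S,7R,8R,10R) | C1C(=O)O[C@H]2/C=C(/C)[C@H](O[Si](C)(C)C(C)(C)C)[C@@H]3O[C@H]3[C@](C)(O[Si](CC)(CC)CC)C[C@@H](OC(=O)/C(C)=C/C)[C@@H]12 | intermediate
34 | lithium enolate of lactone 33, C11=C12 (not isolated) | C1=C([O-])O[C@H]2/C=C(/C)[C@H](O[Si](C)(C)C(C)(C)C)[C@@H]3O[C@H]3[C@](C)(O[Si](CC)(CC)CC)C[C@@H](OC(=O)/C(C)=C/C)[C@@H]12.[Li+] | intermediate
35 | C11 dimethylaminomethyl lactone, C11 configuration not assigned (not isolated) | CN(C)CC1C(=O)O[C@H]2/C=C(/C)[C@H](O[Si](C)(C)C(C)(C)C)[C@@H]3O[C@H]3[C@](C)(O[Si](CC)(CC)CC)C[C@@H](OC(=O)/C(C)=C/C)[C@@H]12 | intermediate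
36 | C11 trimethylammoniomethyl lactone iodide, C11 configuration not assigned (not isolated) | C[N+](C)(C)CC1C(=O)O[C@H]2/C=C(/C)[C@H](O[Si](C)(C)C(C)(C)C)[C@@H]3O[C@H]3[C@](C)(O[Si](CC)(CC)CC)C[C@@H](OC(=O)/C(C)=C/C)[C@@H]12.[I-] | intermediate
37 | α-methylene lactone (1R,2R,3S,6S,7R,8R,10R), 3-OTBS, 10-OTES | C=C1C(=O)O[C@H]2/C=C(/C)[C@H](O[Si](C)(C)C(C)(C)C)[C@@H]3O[C@H]3[C@](C)(O[Si](CC)(CC)CC)C[C@@H](OC(=O)/C(C)=C/C)[C@@H]12 | intermediate
38 | C3,C10 diol (1R,2S,3S,6S,7R,8R,10R) | C=C1C(=O)O[C@H]2/C=C(/C)[C@H](O)[C@@H]3O[C@H]3[C@](C)(O)C[C@@H](OC(=O)/C(C)=C/C)[C@@H]12 | intermediate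
39 | CNP0383091.1 (1R,2R,6S,7R,8R,10R) | C=C1C(=O)O[C@H]2/C=C(/C)C(=O)[C@@H]3O[C@H]3[C@](C)(O)C[C@@H](OC(=O)/C(C)=C/C)[C@@H]12 | target

Totals
Total step count: 23. Longest linear sequence: 19 steps (steps 1–8 and 13–23); steps 9–12 are a four-step side branch.

Steps most likely to fail

Step 17. Three processes threaten it: the dipole may dimerise or oligomerise faster than the strained ten-membered closure, the addition may leak into the nine-membered fused regiochemistry, or the dipole may reach the wrong alkene face if the tether does not fold as modelled. The fallback exchanges the order of the two unions: the cycloaddition becomes intermolecular and the ring is closed at C3–C4 by an intramolecular Nozaki–Hiyama–Kishi reaction. It sets out from epoxy alcohol 9 and comes back at isoxazoline 26. Silylation of 9 (tBuMe2SiCl, imidazole) gives the primary TBS ether F1. Swern oxidation of its primary TES ether gives the C8 aldehyde F2, and hydroxylamine gives the oxime F3. Oxidation of F3 with PhI(OAc)2 in the presence of excess dienyl iodide 17 generates the nitrile oxide F4, which adds to the C6=C7 alkene of 17 to give the trans isoxazoline F5. The diastereomer with the C6/C7 configuration of 26 is separated from its partner. Buffered HF·pyridine frees the primary alcohol F6, Dess–Martin oxidation gives the epoxy aldehyde F7, and CrCl2/NiCl2 at high dilution closes the ten-membered ring to the macrocyclic C3 alcohol F8. Silylation of F8 with tBuMe2SiOTf returns to 26; the C3 epimer would serve equally, since C3 ends as the ketone.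

Step 19. Hydride may be delivered to the wrong carbonyl face if the ring torsion about C7–C8 differs from the model, giving the C8 epimer or a mixture. The fallback replaces stereoselective reduction plus retentive acylation by invertive esterification. It sets out from keto lactone 29 and comes back at tiglate 33. Reduction of 29 with a hydride chosen for the opposite face (or collection of the unwanted epimer from step 19) gives the 8S alcohol F9. Mitsunobu reaction of F9 with tiglic acid 31 (PPh3, DIAD, PhMe) installs the ester with inversion and gives 33, so both C8 epimers converge.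

Step 21. The lactone enolate may attack the neighbouring tiglate carbonyl through a five-membered transition state (acyl transfer), or the base may attack the tiglate itself. The fallback moves the methylenation ahead of the acylation. It sets out from alcohol 30 and comes back at α-methylene lactone 37. Silylation of 30 (Me3SiCl, imidazole) gives the C8 TMS ether F10. LiN(SiMe3)2 gives the lithium enolate F11, CH2=NMe2+ I− gives the Mannich base F12, MeI gives the ammonium iodide F13, and NaHCO3 gives the α-methylene lactone TMS ether F14. Citric acid in MeOH at 0 °C removes only the secondary TMS group to give the C8 alcohol F15. Acylation of F15 with mixed anhydride 32 and DMAP gives 37.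

Further compounds
F1 | step 17 | tert-butyl-[[(2S,3R)-3-[(2R)-2,4-bis(triethylsilyloxy)butan-2-yl]oxiran-2-yl]methoxy]dimethylsilane | CC(C)(C)[Si](C)(C)OC[C@@H]1O[C@H]1[C@](C)(O[Si](CC)(CC)CC)CCO[Si](CC)(CC)CC
F2 | step 17 | C8 aldehyde of F1 (3-[(2R)-4-oxo-2-(triethylsilyloxy)butan-2-yl] epoxide, primary OTBS) | CC(C)(C)[Si](C)(C)OC[C@@H]1O[C@H]1[C@](C)(O[Si](CC)(CC)CC)CC=O
F3 | step 17 | C8 E-aldoxime of F2 | CC(C)(C)[Si](C)(C)OC[C@@H]1O[C@H]1[C@](C)(O[Si](CC)(CC)CC)C/C=N/O
F4 | step 17 | C8 nitrile oxide from F3 (not isolated) | CC(C)(C)[Si](C)(C)OC[C@@H]1O[C@H]1[C@](C)(O[Si](CC)(CC)CC)CC#[N+][O-]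
F5 | step 17 | open-chain trans isoxazoline: C8 substituent at position 3, CH2CO2Me at position 4 (C7), (Z)-2-iodoprop-1-enyl at position 5 (C6), C6/C7 as in 26 | COC(=O)C[C@H]1[C@H](/C=C(/C)I)ON=C1C[C@@](C)(O[Si](CC)(CC)CC)[C@@H]2O[C@H]2CO[Si](C)(C)C(C)(C)C
F6 | step 17 | primary C3 alcohol from F5 | COC(=O)C[C@H]1[C@H](/C=C(/C)I)ON=C1C[C@@](C)(O[Si](CC)(CC)CC)[C@@H]2O[C@H]2CO
F7 | step 17 | C3 epoxy aldehyde from F6 | COC(=O)C[C@H]1[C@H](/C=C(/C)I)ON=C1C[C@@](C)(O[Si](CC)(CC)CC)[C@@H]2O[C@H]2C=O
F8 | step 17 | bridged isoxazoline with free 3S hydroxyl (26 without the TBS group) | COC(=O)C[C@H]1[C@@H]2/C=C(/C)[C@H](O)[C@@H]3O[C@H]3[C@](C)(O[Si](CC)(CC)CC)CC1=NO2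
F9 | step 19 | 8S alcohol (C8 epimer of 30) | C1C(=O)O[C@H]2/C=C(/C)[C@H](O[Si](C)(C)C(C)(C)C)[C@@H]3O[C@H]3[C@](C)(O[Si](CC)(CC)CC)C[C@H](O)[C@@H]12
F10 | step 21 | C8 trimethylsilyl ether of 30 | C1C(=O)O[C@H]2/C=C(/C)[C@H](O[Si](C)(C)C(C)(C)C)[C@@H]3O[C@H]3[C@](C)(O[Si](CC)(CC)CC)C[C@@H](O[Si](C)(C)C)[C@@H]12
F11 | step 21 | lithium enolate of F10 (not isolated) | C1=C([O-])O[C@H]2/C=C(/C)[C@H](O[Si](C)(C)C(C)(C)C)[C@@H]3O[C@H]3[C@](C)(O[Si](CC)(CC)CC)C[C@@H](O[Si](C)(C)C)[C@@H]12.[Li+]
F12 | step 21 | C11 dimethylaminomethyl lactone from F11, C11 not assigned (not isolated) | CN(C)CC1C(=O)O[C@H]2/C=C(/C)[C@H](O[Si](C)(C)C(C)(C)C)[C@@H]3O[C@H]3[C@](C)(O[Si](CC)(CC)CC)C[C@@H](O[Si](C)(C)C)[C@@H]12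
F13 | step 21 | C11 trimethylammoniomethyl lactone iodide from F12 (not isolated) | C[N+](C)(C)CC1C(=O)O[C@H]2/C=C(/C)[C@H](O[Si](C)(C)C(C)(C)C)[C@@H]3O[C@H]3[C@](C)(O[Si](CC)(CC)CC)C[C@@H](O[Si](C)(C)C)[C@@H]12.[I-]
F14 | step 21 | α-methylene lactone C8 trimethylsilyl ether | C=C1C(=O)O[C@H]2/C=C(/C)[C@H](O[Si](C)(C)C(C)(C)C)[C@@H]3O[C@H]3[C@](C)(O[Si](CC)(CC)CC)C[C@@H](O[Si](C)(C)C)[C@@H]12
F15 | step 21 | α-methylene lactone C8 alcohol | C=C1C(=O)O[C@H]2/C=C(/C)[C@H](O[Si](C)(C)C(C)(C)C)[C@@H]3O[C@H]3[C@](C)(O[Si](CC)(CC)CC)C[C@@H](O)[C@@H]12
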